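# Proposed synthesis of caraganin A by a three-component ortho-quinone methide union on the intact isoflavone

## Analysis of the target

Caraganin A (18) is a 3-arylchromen-4-one. Ring A (the benzo ring, with a hydrogen-bonded 5-OH and a 7-OMe) is fused to the pyranone ring C, and C3 carries ring B, a 2',4'-dihydroxyphenyl group. C5' of ring B bears the only stereocentre, the methine Cα. Its other two carbon substituents are ring D (2,4-dimethoxyphenyl) and the Cβ=Cγ bond of an (E)-styryl unit that ends in ring E (4-hydroxyphenyl). Cα is R: ring D outranks ring B because the oxygen ortho to its attachment point carries carbon, whereas O4' carries hydrogen; the alkenyl carbon ranks third. Nothing else in the molecule can relay chirality, and the three sp2 groups on Cα are of similar size, so the configuration must come from a catalyst or reagent. The compound is sensitive in several ways. The pyranone C2 is open to nucleophiles and strong base. The C2=C3 and styryl double bonds exclude late hydrogenation. Acid can add the free O4'–H across the electron-rich styrene to give a 2,4-diarylchromane. Four phenols must be told apart, and rings A, B and D are all electron-rich. The feature used here is that the free O4' hydroxyl is ortho to C5'. Cα can therefore be the exocyclic carbon of an ortho-quinone methide across C4' and C5', an electrophile that forms from a phenol and an aldehyde and accepts an alkenyl nucleophile.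

## Retrosynthetic reasoning

**18 ⇒ 17.** The end of the route is fixed first, because the target tolerates neither acid nor hydrogen. The O2' and ring E hydroxyls are masked as silyl ethers in 17, so that the last step cuts only two O–Si bonds with buffered fluoride. O4' and the chelated O5 are already free. The forward step must release both phenols without touching the styrene, the pyranone or Cα.

**17 ⇒ 9 + 15 + 14.** Both bonds cut here, C5'–Cα and Cα–Cβ, start at the stereocentre. Cutting them together reduces 17 to three achiral pieces: the complete isoflavone phenol 9, aldehyde 15 (whose carbonyl carbon becomes Cα) and alkenylboronate 14. Cutting at C3–C1' or at Cα–ring D instead would leave a chiral fragment to be made separately and carried through heterocycle construction. In the forward direction 9 and 15 must join only at C5' and pass through quinone methide 16. A chiral biphenol bound to boron must then deliver the styryl group to one face with retention of the E geometry. No ring is formed.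

**9 ⇒ 8 ⇒ 3 + 7.** The C3–C1' bond between the pyranone and ring B is the standard cross-coupling cut of an isoflavone. It gives 3-iodochromone 3 and arylboronate 7. Ring B must arrive with O2' silylated and O4' separately addressable, so 7 carries a triisopropylsilyl ether ortho to boron and a benzyl ether para to it. The benzyl group is removed by hydrogenolysis (8 → 9) at a stage where no styrene is present.

**3 ⇒ 2 ⇒ 1.** The pyranone is opened at O1–C2 and the C3–I bond is removed, which leads to enaminone 2 and then to the symmetrical acetophenone 1. Because the two hydroxyls of 1 are equivalent, ring closure can give only one chromone, and the hydroxyl left over is the chelated 5-OH of the target. No protecting group is needed on ring A.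

**7 ⇒ 6 ⇒ 5 ⇒ 4.** The C–B bond is traced to the C–Br bond of 6 through a palladium-catalysed borylation. An aryl anion ortho to a silyloxy group would draw silicon from oxygen to carbon, so a halogen–metal exchange is avoided. The O–Si bond of 6 leads to bromophenol 5, and the benzyl ether of 5 to 4-bromoresorcinol 4, alkylated at the hydroxyl remote from bromine.

**14 ⇒ 12 ⇒ 11 ⇒ 10.** The alkenyl C–B bond comes from syn hydroboration of terminal alkyne 12 (through 13), which fixes the E geometry. The alkyne comes from aldehyde 11 by a one-carbon homologation under aprotic conditions. Alkoxide-based homologations would remove the aryl silyl ether, which is activated by the para formyl group. Aldehyde 11 is the silyl ether of 10. Aldehyde 15 is purchased.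

## Alternatives that were turned down

**Alternative 1: aryne annulation that builds ring A and the pyranone.**
- Disconnection: O1–C8a and C4–C4a.
- Forward key step: a fluoride source releases an aryne from silyl triflate A2. The enol oxygen of the chiral α-formyl arylacetate A3 adds to the aryne carbon remote from the flanking methoxy group, and the resulting aryl anion closes onto the ester to give A1.
- For it: the distortion of the methoxy-substituted aryne dictates the correct 5,7-dioxygenation, and two bonds and a ring form in one step under non-acidic conditions. On ring A regiochemistry it is as strong as the chosen route.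
- Against it: A3 must already contain Cα, the styrene and all of ring B, so the asymmetric step and several further steps come before the key step. C-arylation of the enolate competes with O-arylation. A1 carries a 5-OMe and three acetal ethers, so the end game needs a Lewis acid for the chelation-directed demethylation and protic acid for the acetals. These are the conditions under which O4'–H adds to the styrene.
- Comparison: the chosen route forms the stereocentre last on a finished heterocycle and ends with fluoride only.

**Alternative 2: pyranone closed at C4–C4a by Friedel–Crafts acylation.**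
- Disconnection: C4–C4a.
- Forward key step: the (Z)-aryloxyacrylic acid A5 is converted to its acid chloride and, with a zinc Lewis acid, acylates the ortho carbon of its symmetrical dimethoxyphenoxy ring to give A4.
- For it: acylation of such an electron-rich ring is dependable, and the symmetry of the nucleophilic ring removes any regiochemical question. The ring closure itself is better precedented than the key step chosen here.
- Against it: acid chloride formation and Lewis acid act on a substrate that holds an ionisable, doubly benzylic allylic methine and an electron-rich styrene. The Z geometry of A5 can be lost by reversible conjugate addition. The three benzyl ethers of A4 cannot be hydrogenolysed beside two C=C bonds, so a boron Lewis acid would have to remove them together with the 5-O-methyl group. This again brings the acid sensitivity to the last step. The chiral half needs its own asymmetric synthesis.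
- Comparison: the chosen strategy offers step economy and a neutral end game in place of this reliability.

**Alternative 3: photoredox arylation and annulation of a symmetrical enaminone.**
- Disconnection: C3–C1' and O1–C2.
- Forward key step: under blue light with a ruthenium photocatalyst, diazonium salt A7 gives an aryl radical that attacks the α-carbon of enaminone 2. A phenolic oxygen then closes the pyranone with loss of the amine, giving A6.
- For it: it uses the same enaminone 2 as the chosen route and delivers the 5-OH/7-OMe pattern directly, with no demethylation. In this respect it equals the chosen route.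
- Against it: A7 is a diazonium ion on a ring that carries two acid-labile acetals, and it is prepared from an aniline that needs extra steps. It sits in a molecule with an electron-rich styrene and a dimethoxyarene, both good partners for azo coupling and for intermolecular radical addition. The weak Cα–H bond is a hydrogen-atom donor. Acetal removal at the end requires acid.
- Comparison: the chosen route keeps radicals and acid away from the stereocentre and needs no nitrogen chemistry.

Key step: step 11

Assumption: (R)-3,3'-dibromo-1,1'-bi-2-naphthol is taken as the antipode that gives (R)-17; if a first run shows the opposite sense, the (S)-catalyst is used and nothing else changes.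

## Route

**Step 1**
Reactants: 1 2',6'-dihydroxy-4'-methoxyacetophenone
Product: 2 (E)-1-(2,6-dihydroxy-4-methoxyphenyl)-3-(dimethylamino)prop-2-en-1-one
Conditions: Me2NCH(OMe)2 (1.5 equiv), PhMe, 85 °C
Reagents that add atoms: N,N-dimethylformamide dimethyl acetal, COC(OC)N(C)C
Why: Amide acetal condensation at the acetyl methyl group gives the vinylogous amide; both phenols are hydrogen-bonded to the ketone and poorly nucleophilic, and limiting the reagent and temperature keeps them from being methylated.

**Step 2**
Reactants: 2 (E)-1-(2,6-dihydroxy-4-methoxyphenyl)-3-(dimethylamino)prop-2-en-1-one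
Product: 3 5-hydroxy-3-iodo-7-methoxy-4H-chromen-4-one
Conditions: I2 (1.2 equiv), CHCl3, rt; aq. Na2S2O3 wash
Reagents that add atoms: iodine, II
Why: Iodine-mediated enaminone cyclisation: the α-carbon is iodinated, a phenolic oxygen attacks the iminium carbon and the amine is lost; the two hydroxyls are equivalent, so one chromone forms and the other hydroxyl remains as the chelated 5-OH.

**Step 3**
Reactants: 4 4-bromoresorcinol
Product: 5 5-(benzyloxy)-2-bromophenol
Conditions: BnBr (1.0 equiv), K2CO3 (1.1 equiv), acetone, reflux
Reagents that add atoms: benzyl bromide, BrCc1ccccc1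
Why: Williamson etherification; the hydroxyl para to bromine is less hindered and gives the more nucleophilic phenoxide, so monoalkylation should favour 5, and the regioisomer and bis-ether are removed by chromatography.

**Step 4**
Reactants: 5 5-(benzyloxy)-2-bromophenol
Product: 6 [5-(benzyloxy)-2-bromophenoxy]tri(propan-2-yl)silane
Conditions: TIPSCl (1.3 equiv), imidazole (2.5 equiv), DMF, rt → 40 °C
Reagents that add atoms: chlorotri(propan-2-yl)silane, CC(C)[Si](Cl)(C(C)C)C(C)C
Why: Imidazole-promoted O-silylation of the one remaining phenol; the bulky silyl ether later shields C3' and withstands the coupling base and hydrogenolysis.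

**Step 5**
Reactants: 6 [5-(benzyloxy)-2-bromophenoxy]tri(propan-2-yl)silane
Product: 7 [5-(benzyloxy)-2-(4,4,5,5-tetramethyl-1,3,2-dioxaborolan-2-yl)phenoxy]tri(propan-2-yl)silane
Conditions: B2pin2 (1.3 equiv), PdCl2(dppf) (5 mol%), KOAc (3 equiv), 1,4-dioxane, 90 °C
Reagents that add atoms: bis(pinacolato)diboron, CC1(C)OB(OC1(C)C)B1OC(C)(C)C(C)(C)O1
Why: Miyaura borylation replaces bromine by boron without an aryl anion, which would trigger migration of silicon from the ortho oxygen to carbon.

**Step 6**
Reactants: 3 5-hydroxy-3-iodo-7-methoxy-4H-chromen-4-one; 7 [5-(benzyloxy)-2-(4,4,5,5-tetramethyl-1,3,2-dioxaborolan-2-yl)phenoxy]tri(propan-2-yl)silane (1.3 equiv)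
Product: 8 3-[4-(benzyloxy)-2-(triisopropylsilyloxy)phenyl]-5-hydroxy-7-methoxy-4H-chromen-4-one
Conditions: Pd(OAc)2 (5 mol%), SPhos (10 mol%), K3PO4 (3 equiv), PhMe/H2O 10:1, 60 °C
Reagents that add atoms: none
Why: Suzuki–Miyaura coupling; 3-iodochromones add readily to zerovalent palladium, the biaryl phosphine speeds transmetalation of the ortho-substituted boronate, and the two-phase phosphate medium keeps hydroxide away from the silyl ether and the pyranone.

**Step 7**
Reactants: 8 3-[4-(benzyloxy)-2-(triisopropylsilyloxy)phenyl]-5-hydroxy-7-methoxy-4H-chromen-4-one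
Product: 9 5-hydroxy-3-[4-hydroxy-2-(triisopropylsilyloxy)phenyl]-7-methoxy-4H-chromen-4-one
Conditions: H2 (1 atm), Pd/C (10 wt%), EtOAc, rt, stopped after one equivalent of uptake
Reagents that add atoms: none
Why: Hydrogenolysis of a benzyl aryl ether is faster than reduction of the tetrasubstituted, conjugated C2=C3 bond; the silyl ether is inert, so only O4' is set free.

**Step 8**
Reactants: 10 4-hydroxybenzaldehyde
Product: 11 4-(tert-butyldimethylsilyloxy)benzaldehyde
Conditions: TBSCl (1.1 equiv), imidazole (2.2 equiv), CH2Cl2, rt
Reagents that add atoms: tert-butylchlorodimethylsilane, CC(C)(C)[Si](C)(C)Cl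
Why: Standard phenol silylation; the group lasts through the aprotic steps to the end and leaves with the other silyl ether.

**Step 9**
Reactants: 11 4-(tert-butyldimethylsilyloxy)benzaldehyde
Product: 12 tert-butyl(4-ethynylphenoxy)dimethylsilane
Conditions: Me3SiCHN2 (1.2 equiv), LiN(i-Pr)2 (1.2 equiv), THF, −78 °C → rt; H2O
Reagents that add atoms: trimethylsilyldiazomethane, C[Si](C)(C)C=[N+]=[N-]
Why: Colvin rearrangement: the lithiated silyl diazomethane adds to the aldehyde, Peterson-type elimination and loss of nitrogen follow, and a 1,2-shift gives the terminal alkyne; the medium is aprotic, so the aryl silyl ether is not cleaved.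

**Step 10**
Reactants: 12 tert-butyl(4-ethynylphenoxy)dimethylsilane
Product: 14 diethyl [(E)-2-{4-[tert-butyl(dimethyl)silyloxy]phenyl}ethenyl]boronate, via alkenylbis(isopinocampheyl)borane 13 (not isolated)
Conditions: (−)-Ipc2BH (1.05 equiv), THF, 0 °C → rt; then CH3CHO (10 equiv), 0 → 40 °C; volatiles removed under high vacuum, product kept under argon
Reagents that add atoms: (−)-diisopinocampheylborane, C[C@H]1[C@H](B[C@@H]3C[C@@H]4C[C@H]([C@H]3C)C4(C)C)C[C@@H]2C[C@H]1C2(C)C; acetaldehyde, CC=O
Why: Syn, anti-Markovnikov hydroboration by the hindered dialkylborane gives 13 with E geometry; acetaldehyde then removes both isopinocampheyl groups as α-pinene by β-hydride transfer and leaves two ethoxy groups on boron, and all by-products are volatile, so no chromatography is needed.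

**Step 11**
Reactants: 9 5-hydroxy-3-[4-hydroxy-2-(triisopropylsilyloxy)phenyl]-7-methoxy-4H-chromen-4-one; 15 2,4-dimethoxybenzaldehyde (1.5 equiv); 14 diethyl [(E)-2-{4-[tert-butyl(dimethyl)silyloxy]phenyl}ethenyl]boronate (2.5 equiv)
Product: 17 3-{5-[(1R,2E)-3-{4-[tert-butyl(dimethyl)silyloxy]phenyl}-1-(2,4-dimethoxyphenyl)prop-2-en-1-yl]-4-hydroxy-2-(triisopropylsilyloxy)phenyl}-5-hydroxy-7-methoxy-4H-chromen-4-one (bis-silyl ether of caraganin A), via ortho-quinone methide 16 (not isolated)
Conditions: (R)-3,3'-dibromo-1,1'-bi-2-naphthol (20 mol%), 4 Å MS, PhMe, rt → 40 °C; pH 7 phosphate buffer work-up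
Reagents that add atoms: none
Why: Exchange of an ethoxy group ties boron to O4' of 9, the boron-activated aldehyde 15 is attacked by C5' in an ortho-directed Friedel–Crafts hydroxyalkylation, and loss of the boron-bound oxygen gives quinone methide 16, which the 2,4-dimethoxyphenyl group stabilises. The alkenylboronate that has exchanged ethoxy for the biphenol binds the quinone methide oxygen and passes its styryl group to the exocyclic carbon through a closed six-membered transition state, which restores the aromaticity of ring B. The closest known reaction is the chiral biphenol-catalysed three-component condensation of electron-rich phenols, aryl aldehydes and alkenylboronates, a Petasis-type process through ortho-quinone methides; here it is applied to a phenol that is part of an isoflavone. No ring is closed. Cα is set by the axially chiral biphenol on boron, whose mixed boronate is more Lewis acidic than 14, so the catalysed transfer should outrun the racemic one. Site selectivity rests on O4' being the only free, non-chelated phenol: C5' is ortho to it and para to O2', C3' is screened by the triisopropylsilyl group, and ring A is deactivated by the C4 carbonyl with its 5-OH held in a hydrogen bond. The E geometry is carried over because alkenyl transfer from boron is stereoretentive. The excess of 14 covers any boronate bound at the 5-OH/C4=O site, and the sieves prevent hydrolysis of the boronates.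

**Step 12**
Reactants: 17 3-{5-[(1R,2E)-3-{4-[tert-butyl(dimethyl)silyloxy]phenyl}-1-(2,4-dimethoxyphenyl)prop-2-en-1-yl]-4-hydroxy-2-(triisopropylsilyloxy)phenyl}-5-hydroxy-7-methoxy-4H-chromen-4-one
Product: 18 caraganin A, 3-{5-[(1R,2E)-1-(2,4-dimethoxyphenyl)-3-(4-hydroxyphenyl)prop-2-en-1-yl]-2,4-dihydroxyphenyl}-5-hydroxy-7-methoxy-4H-chromen-4-one
Conditions: Bu4NF (3 equiv), AcOH (3 equiv), THF, 0 °C → rt; pH 7 buffer
Reagents that add atoms: none
Why: Fluoride cleaves both aryl silyl ethers; acetic acid protonates the phenoxides as they form, so neither base-induced migration of the double bond nor acid-induced chromane formation should occur, and Cα is not touched.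

## Compound list

1 | 2',6'-dihydroxy-4'-methoxyacetophenone | COc1cc(O)c(C(C)=O)c(O)c1 | starting material
2 | (E)-1-(2,6-dihydroxy-4-methoxyphenyl)-3-(dimethylamino)prop-2-en-1-one | COc1cc(O)c(C(=O)/C=C/N(C)C)c(O)c1 | intermediate
3 | 5-hydroxy-3-iodo-7-methoxy-4H-chromen-4-one | COc1cc(O)c2c(c1)occ(I)c2=O | intermediate
4 | 4-bromoresorcinol (4-bromobenzene-1,3-diol) | Oc1ccc(Br)c(O)c1 | starting material
5 | 5-(benzyloxy)-2-bromophenol | Oc1cc(OCc2ccccc2)ccc1Br | intermediate
6 | [5-(benzyloxy)-2-bromophenoxy]tri(propan-2-yl)silane | CC(C)[Si](Oc1cc(OCc2ccccc2)ccc1Br)(C(C)C)C(C)C | intermediate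
7 | [5-(benzyloxy)-2-(4,4,5,5-tetramethyl-1,3,2-dioxaborolan-2-yl)phenoxy]tri(propan-2-yl)silane | CC(C)[Si](Oc1cc(OCc2ccccc2)ccc1B1OC(C)(C)C(C)(C)O1)(C(C)C)C(C)C | intermediate
8 | 3-[4-(benzyloxy)-2-(triisopropylsilyloxy)phenyl]-5-hydroxy-7-methoxy-4H-chromen-4-one | COc1cc(O)c2c(c1)occ(-c1ccc(OCc3ccccc3)cc1O[Si](C(C)C)(C(C)C)C(C)C)c2=O | intermediate
9 | 5-hydroxy-3-[4-hydroxy-2-(triisopropylsilyloxy)phenyl]-7-methoxy-4H-chromen-4-one | COc1cc(O)c2c(c1)occ(-c1ccc(O)cc1O[Si](C(C)C)(C(C)C)C(C)C)c2=O | intermediate
10 | 4-hydroxybenzaldehyde | O=Cc1ccc(O)cc1 | starting material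
11 | 4-(tert-butyldimethylsilyloxy)benzaldehyde | CC(C)(C)[Si](C)(C)Oc1ccc(C=O)cc1 | intermediate
12 | tert-butyl(4-ethynylphenoxy)dimethylsilane | C#Cc1ccc(O[Si](C)(C)C(C)(C)C)cc1 | intermediate
13 | [(E)-2-{4-[tert-butyl(dimethyl)silyloxy]phenyl}ethenyl]bis[(1R,2S,3R,5R)-2,6,6-trimethylbicyclo[3.1.1]heptan-3-yl]borane | C[C@H]1[C@H](B(/C=C/c3ccc(O[Si](C)(C)C(C)(C)C)cc3)[C@@H]3C[C@@H]4C[C@H]([C@H]3C)C4(C)C)C[C@@H]2C[C@H]1C2(C)C | intermediate
14 | diethyl [(E)-2-{4-[tert-butyl(dimethyl)silyloxy]phenyl}ethenyl]boronate | CCOB(OCC)/C=C/c1ccc(O[Si](C)(C)C(C)(C)C)cc1 | intermediate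
15 | 2,4-dimethoxybenzaldehyde | COc1ccc(C=O)c(OC)c1 | starting material
16 | (6E)-6-[(2,4-dimethoxyphenyl)methylidene]-4-(5-hydroxy-7-methoxy-4-oxo-4H-chromen-3-yl)-3-(triisopropylsilyloxy)cyclohexa-2,4-dien-1-one (E geometry expected on steric grounds) | COc1ccc(/C=C2\C=C(-c3coc4cc(OC)cc(O)c4c3=O)C(O[Si](C(C)C)(C(C)C)C(C)C)=CC2=O)c(OC)c1 | intermediate
17 | 3-{5-[(1R,2E)-3-{4-[tert-butyl(dimethyl)silyloxy]phenyl}-1-(2,4-dimethoxyphenyl)prop-2-en-1-yl]-4-hydroxy-2-(triisopropylsilyloxy)phenyl}-5-hydroxy-7-methoxy-4H-chromen-4-one | COc1ccc([C@H](/C=C/c2ccc(O[Si](C)(C)C(C)(C)C)cc2)c2cc(-c3coc4cc(OC)cc(O)c4c3=O)c(O[Si](C(C)C)(C(C)C)C(C)C)cc2O)c(OC)c1 | intermediate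
18 | caraganin A, 3-{5-[(1R,2E)-1-(2,4-dimethoxyphenyl)-3-(4-hydroxyphenyl)prop-2-en-1-yl]-2,4-dihydroxyphenyl}-5-hydroxy-7-methoxy-4H-chromen-4-one | COc1ccc([C@H](/C=C/c2ccc(O)cc2)c2cc(-c3coc4cc(OC)cc(O)c4c3=O)c(O)cc2O)c(OC)c1 | target

## Step count and risk

Total step count: 12. Longest linear sequence: 7 steps (steps 3, 4, 5, 6, 7, 11, 12, from 4 to 18).

**Step 11 (key step).**
- What may go wrong: the first C–C bond may form slowly, because ring B has only one free hydroxyl and is attached to an electron-poor pyranone. The 5-OH/C4=O pair may bind boronate. Uncatalysed alkenyl transfer may erode the facial selectivity. A second molecule of 9 may capture 16. Ring A may be attacked at C6 or C8.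
- Fallback: the same condensation is run one stage earlier, on a ring B phenol that lacks the chelating hydroxyketone. It sets out from 7. Hydrogenolysis (H2, Pd/C, EtOAc) gives 4-(4,4,5,5-tetramethyl-1,3,2-dioxaborolan-2-yl)-3-(triisopropylsilyloxy)phenol F1, whose pinacol boronate is inert to biphenol exchange. F1 is combined with 15 and 14 under the conditions of step 11 to give the (R)-configured adduct 2-[(1R,2E)-3-{4-[tert-butyl(dimethyl)silyloxy]phenyl}-1-(2,4-dimethoxyphenyl)prop-2-en-1-yl]-4-(4,4,5,5-tetramethyl-1,3,2-dioxaborolan-2-yl)-5-(triisopropylsilyloxy)phenol F2. Suzuki–Miyaura coupling of F2 with 3 (Pd(OAc)2, SPhos, K3PO4, PhMe/H2O) then comes back to the route at 17.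

**Step 6.**
- What may go wrong: transmetalation may be slow next to the bulky silyloxy group, and the electron-rich boronate may undergo protodeboronation. The silyl ether may be lost and the pyranone opened by aqueous base.
- Fallback: the silyl group is attached after the coupling. It sets out from 5. Miyaura borylation of the free bromophenol (B2pin2, PdCl2(dppf), KOAc, dioxane) gives 5-(benzyloxy)-2-(4,4,5,5-tetramethyl-1,3,2-dioxaborolan-2-yl)phenol F3, an ortho-hydroxyaryl boronate of a type that couples readily. Coupling with 3 under the conditions of step 6 gives 3-[4-(benzyloxy)-2-hydroxyphenyl]-5-hydroxy-7-methoxy-4H-chromen-4-one F4. Silylation (TIPSCl, imidazole, DMF, 40 °C; the chelated 5-OH stays free) comes back at 8.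

**Step 3.**
- What may go wrong: the two hydroxyls of 4 may be discriminated poorly, and dialkylation may occur.
- Fallback: the position is differentiated by the size of silyl groups and benzyl is not used. It sets out from 4. TBSCl (1.0 equiv), imidazole, CH2Cl2 at −20 °C should silylate only the unhindered hydroxyl, giving 2-bromo-5-(tert-butyldimethylsilyloxy)phenol F5. TIPSCl and imidazole in DMF give tert-butyl[4-bromo-3-(triisopropylsilyloxy)phenoxy]dimethylsilane F6. Miyaura borylation gives tert-butyldimethyl[4-(4,4,5,5-tetramethyl-1,3,2-dioxaborolan-2-yl)-3-(triisopropylsilyloxy)phenoxy]silane F7. Coupling with 3 gives 3-[4-(tert-butyldimethylsilyloxy)-2-(triisopropylsilyloxy)phenyl]-5-hydroxy-7-methoxy-4H-chromen-4-one F8. Catalytic K2CO3 in MeOH at 0 °C removes the smaller, unhindered aryl silyl ether much faster than the triisopropylsilyl ether and comes back at 9, so that steps 3 to 7 are bypassed.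

**Step 10.**
- What may go wrong: the second isopinocampheyl group may be displaced incompletely, and the diethyl boronate may hydrolyse on handling. Either would lower the quality of 14 and so the selectivity of step 11.
- Fallback: it passes through a boronic acid that can be purified. It sets out from 12. Catecholborane in THF at 70 °C gives 2-[(E)-2-{4-[tert-butyl(dimethyl)silyloxy]phenyl}ethenyl]-1,3,2-benzodioxaborole F9. Stirring with water gives [(E)-2-{4-[tert-butyl(dimethyl)silyloxy]phenyl}ethenyl]boronic acid F10, which is recrystallised. Esterification with ethanol over 4 Å sieves in CH2Cl2 comes back at 14.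

## Further compounds

F1 | step 11 | 4-(4,4,5,5-tetramethyl-1,3,2-dioxaborolan-2-yl)-3-(triisopropylsilyloxy)phenol | CC(C)[Si](Oc1cc(O)ccc1B1OC(C)(C)C(C)(C)O1)(C(C)C)C(C)C
F2 | step 11 | 2-[(1R,2E)-3-{4-[tert-butyl(dimethyl)silyloxy]phenyl}-1-(2,4-dimethoxyphenyl)prop-2-en-1-yl]-4-(4,4,5,5-tetramethyl-1,3,2-dioxaborolan-2-yl)-5-(triisopropylsilyloxy)phenol | COc1ccc([C@H](/C=C/c2ccc(O[Si](C)(C)C(C)(C)C)cc2)c2cc(B3OC(C)(C)C(C)(C)O3)c(O[Si](C(C)C)(C(C)C)C(C)C)cc2O)c(OC)c1
F3 | step 6 | 5-(benzyloxy)-2-(4,4,5,5-tetramethyl-1,3,2-dioxaborolan-2-yl)phenol | Oc1cc(OCc2ccccc2)ccc1B1OC(C)(C)C(C)(C)O1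
F4 | step 6 | 3-[4-(benzyloxy)-2-hydroxyphenyl]-5-hydroxy-7-methoxy-4H-chromen-4-one | COc1cc(O)c2c(c1)occ(-c1ccc(OCc3ccccc3)cc1O)c2=O
F5 | step 3 | 2-bromo-5-(tert-butyldimethylsilyloxy)phenol | Oc1cc(O[Si](C)(C)C(C)(C)C)ccc1Br
F6 | step 3 | tert-butyl[4-bromo-3-(triisopropylsilyloxy)phenoxy]dimethylsilane | CC(C)[Si](Oc1cc(O[Si](C)(C)C(C)(C)C)ccc1Br)(C(C)C)C(C)C
F7 | step 3 | tert-butyldimethyl[4-(4,4,5,5-tetramethyl-1,3,2-dioxaborolan-2-yl)-3-(triisopropylsilyloxy)phenoxy]silane | CC(C)[Si](Oc1cc(O[Si](C)(C)C(C)(C)C)ccc1B1OC(C)(C)C(C)(C)O1)(C(C)C)C(C)C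
F8 | step 3 | 3-[4-(tert-butyldimethylsilyloxy)-2-(triisopropylsilyloxy)phenyl]-5-hydroxy-7-methoxy-4H-chromen-4-one | COc1cc(O)c2c(c1)occ(-c1ccc(O[Si](C)(C)C(C)(C)C)cc1O[Si](C(C)C)(C(C)C)C(C)C)c2=O
F9 | step 10 | 2-[(E)-2-{4-[tert-butyl(dimethyl)silyloxy]phenyl}ethenyl]-1,3,2-benzodioxaborole | CC(C)(C)[Si](C)(C)Oc1ccc(/C=C/B2Oc3ccccc3O2)cc1
F10 | step 10 | [(E)-2-{4-[tert-butyl(dimethyl)silyloxy]phenyl}ethenyl]boronic acid | CC(C)(C)[Si](C)(C)Oc1ccc(/C=C/B(O)O)cc1
A1 | alternative 1 | 5-O-methylcaraganin A tris(methoxymethyl) ether | COc1ccc([C@H](/C=C/c2ccc(OCOC)cc2)c2cc(-c3coc4cc(OC)cc(OC)c4c3=O)c(OCOC)cc2OCOC)c(OC)c1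
A2 | alternative 1 | 3,5-dimethoxy-2-(trimethylsilyl)phenyl trifluoromethanesulfonate | COc1cc(OC)c([Si](C)(C)C)c(OS(=O)(=O)C(F)(F)F)c1
A3 | alternative 1 | methyl (Z)-3-hydroxy-2-aryl-prop-2-enoate carrying the complete ring B half, tris(methoxymethyl) ether | COc1ccc([C@H](/C=C/c2ccc(OCOC)cc2)c2cc(/C(=C/O)C(=O)OC)c(OCOC)cc2OCOC)c(OC)c1
A4 | alternative 2 | 5-O-methylcaraganin A tris(benzyl) ether | COc1ccc([C@H](/C=C/c2ccc(OCc3ccccc3)cc2)c2cc(-c3coc4cc(OC)cc(OC)c4c3=O)c(OCc3ccccc3)cc2OCc2ccccc2)c(OC)c1
A5 | alternative 2 | (Z)-3-(3,5-dimethoxyphenoxy)-2-arylprop-2-enoic acid carrying the complete ring B half, tris(benzyl) ether | COc1ccc([C@H](/C=C/c2ccc(OCc3ccccc3)cc2)c2cc(/C(=C/Oc3cc(OC)cc(OC)c3)C(=O)O)c(OCc3ccccc3)cc2OCc2ccccc2)c(OC)c1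
A6 | alternative 3 | caraganin A tris(methoxymethyl) ether | COc1ccc([C@H](/C=C/c2ccc(OCOC)cc2)c2cc(-c3coc4cc(OC)cc(O)c4c3=O)c(OCOC)cc2OCOC)c(OC)c1
A7 | alternative 3 | ring B aryldiazonium tetrafluoroborate with stereocentre and styrene in place, tris(methoxymethyl) ether | COc1ccc([C@H](/C=C/c2ccc(OCOC)cc2)c2cc([N+]#N)c(OCOC)cc2OCOC)c(OC)c1.F[B-](F)(F)F
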